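**Plan**

- The last cuts are the four remaining methyl ethers (BBr3) and the ring A quinone, which is unmasked from a 1,2,4-trimethoxy ring with (NH4)2Ce(NO3)6.
- The 4-hydroxy-2-pyranone is cut at C4–C5 and O1–C2. Its O1–C6–C5 atoms are the enol of the methyl ketone naphthyl–CH2–CO–CH3 and its C2–C3–C4 atoms are a malonyl unit, so the ring can be closed at carbon onto malonyl dichloride.
- The terminal enol silane needed for this comes from an arylacetic Weinreb amide, Me3SiCH2MgCl and a 1,3 carbon-to-oxygen silyl shift.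
- Ring B of the naphthalene is cut at C5–C6 and C7–C8: a trimethoxyhomophthalic anhydride plus an aryl ynone (Tamura annulation).
- Forward order: ring A (from 2,4,5-trimethoxybenzoic acid), then ring B by annulation, then the side chain, then the pyranone ring, then the quinone.
- The target has no stereocentre; the single carbinol centre formed on the way is racemic and is erased by oxidation in step 5.

Key step: step 12

Remark: naphthalene positions are numbered throughout as in the target quinone (C1 and C4 carbonyl carbons, C2 hydroxyl, C5 peri-hydroxyl, C6 aroyl, C7 side chain; ring A = C1–C4, ring B = C5–C8). The hydroxyquinone is treated as its 2-hydroxy-1,4-dione tautomer.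

**Route**

Step 1
Reactants: 1 2,4,5-trimethoxybenzoic acid
Product: 3 3,4,6-trimethoxy-2-methylbenzoic acid, via dilithio salt 2 (not isolated)
Conditions: s-BuLi (2.2 equiv), TMEDA, THF, −78 °C; MeI, −78 °C to rt; aq HCl
Reagents that add atoms: iodomethane, CI; s-BuLi, [Li]C(C)CC (lithium of intermediate 2 only)
Why: Carboxylate-directed ortho-lithiation of the unprotected benzoic acid should occur at C6, the only position ortho to the lithium carboxylate and also flanked by the C5 methoxy group, and the aryllithium is then methylated by MeI.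

Step 2
Reactants: 3 3,4,6-trimethoxy-2-methylbenzoic acid
Product: 5 2-(carboxymethyl)-3,4,6-trimethoxybenzoic acid, via benzylic dianion 4 (not isolated)
Conditions: LiN(i-Pr)2 (2.3 equiv), THF, −78 to 0 °C; CO2, −78 °C; aq HCl
Reagents that add atoms: carbon dioxide, O=C=O; LiN(i-Pr)2, [Li]N(C(C)C)C(C)C (lithium of intermediate 4 only)
Why: Lateral (benzylic) lithiation of the o-toluate dianion, directed by the neighbouring carboxylate, followed by carboxylation of the benzylic organolithium gives the homophthalic acid.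

Step 3
Reactants: 5 2-(carboxymethyl)-3,4,6-trimethoxybenzoic acid
Product: 6 5,6,8-trimethoxyisochromane-1,3-dione
Conditions: AcCl, reflux; evaporate, use directly
Reagents that add atoms: none
Why: Cyclodehydration of the 1,5-diacid through its mixed anhydride with acetyl chloride gives the six-membered homophthalic anhydride.

Step 4
Reactants: 7 tert-butyl(but-3-yn-1-yloxy)dimethylsilane; 8 2,4-dimethoxy-6-methylbenzaldehyde
Product: 10 rac-5-(tert-butyldimethylsilyloxy)-1-(2,4-dimethoxy-6-methylphenyl)pent-2-yn-1-ol, via lithium acetylide 9 (not isolated)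
Conditions: n-BuLi, THF, −78 °C; add 8, −78 to 0 °C; aq NH4Cl
Reagents that add atoms: n-BuLi, [Li]CCCC (lithium of intermediate 9 only)
Why: 1,2-Addition of a lithium acetylide to an aromatic aldehyde; the new carbinol centre forms as a racemate and is removed in step 5.

Step 5
Reactants: 10 rac-5-(tert-butyldimethylsilyloxy)-1-(2,4-dimethoxy-6-methylphenyl)pent-2-yn-1-ol
Product: 11 5-(tert-butyldimethylsilyloxy)-1-(2,4-dimethoxy-6-methylphenyl)pent-2-yn-1-one
Conditions: MnO2 (activated, excess), CH2Cl2, rt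
Reagents that add atoms: none
Why: MnO2 oxidation of a doubly activated (benzylic and propargylic) alcohol gives the ynone and leaves the silyl ether and the alkyne untouched.

Step 6
Reactants: 6 5,6,8-trimethoxyisochromane-1,3-dione; 11 5-(tert-butyldimethylsilyloxy)-1-(2,4-dimethoxy-6-methylphenyl)pent-2-yn-1-one
Product: 14 7-[2-(tert-butyldimethylsilyloxy)ethyl]-6-(2,4-dimethoxy-6-methylbenzoyl)-1,2,4,5-tetramethoxynaphthalene, via sodium enolate 12 (not isolated), via sodium naphthoxide 13 (not isolated)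
Conditions: NaH (1.1 equiv), THF, 0 °C; add 11, 0 °C to rt; then MeI, DMF, rt to 40 °C
Reagents that add atoms: iodomethane, CI; NaH, [Na+].[H-] (sodium of intermediates 12 and 13 only)
Why: Tamura annulation, in which enolate 12 adds through its C4 to the ynone β-carbon (Michael), the resulting allenolate carbon acylates the aryl-bound anhydride carbonyl (Claisen type) and loss of CO2 aromatises ring B, so the aroyl group ends at C6 next to the new C5 oxygen and the side chain at C7; naphthoxide 13 is then O-methylated in the same flask (Williamson).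

Step 7
Reactants: 14 7-[2-(tert-butyldimethylsilyloxy)ethyl]-6-(2,4-dimethoxy-6-methylbenzoyl)-1,2,4,5-tetramethoxynaphthalene
Product: 15 2-[6-(2,4-dimethoxy-6-methylbenzoyl)-1,2,4,5-tetramethoxynaphthalen-7-yl]ethanol
Conditions: HF·pyridine, THF, 0 °C to rt
Reagents that add atoms: none
Why: Fluoride-mediated cleavage of the primary silyl ether is driven by the Si–F bond, and the methyl ethers and the hindered diaryl ketone are inert.

Step 8
Reactants: 15 2-[6-(2,4-dimethoxy-6-methylbenzoyl)-1,2,4,5-tetramethoxynaphthalen-7-yl]ethanol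
Product: 17 2-[6-(2,4-dimethoxy-6-methylbenzoyl)-1,2,4,5-tetramethoxynaphthalen-7-yl]acetic acid, via arylacetaldehyde 16 (not isolated)
Conditions: Dess–Martin periodinane, pyridine, CH2Cl2, 0 °C to rt; then NaClO2, NaH2PO4, 2-methyl-2-butene, t-BuOH/H2O, rt
Reagents that add atoms: sodium chlorite, [Na+].[O-]Cl=O
Why: Dess–Martin oxidation to the aldehyde and Pinnick oxidation of the crude aldehyde to the acid, with 2-methyl-2-butene trapping HOCl so that the electron-rich naphthalene should not be chlorinated.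

Step 9
Reactants: 17 2-[6-(2,4-dimethoxy-6-methylbenzoyl)-1,2,4,5-tetramethoxynaphthalen-7-yl]acetic acid
Product: 19 2-[6-(2,4-dimethoxy-6-methylbenzoyl)-1,2,4,5-tetramethoxynaphthalen-7-yl]-N-methoxy-N-methylacetamide, via acyl imidazolide 18 (not isolated)
Conditions: 1,1′-carbonyldiimidazole, CH2Cl2, rt; then MeNH(OMe)·HCl, rt
Reagents that add atoms: N,O-dimethylhydroxylamine hydrochloride, CNOC.Cl; 1,1′-carbonyldiimidazole, O=C(n1ccnc1)n1ccnc1 (imidazolyl group of intermediate 18 only)
Why: Weinreb amide formation by activation as the acyl imidazolide and aminolysis, a mild neutral activation that should not trigger cyclisation onto the neighbouring ketone.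

Step 10
Reactants: 19 2-[6-(2,4-dimethoxy-6-methylbenzoyl)-1,2,4,5-tetramethoxynaphthalen-7-yl]-N-methoxy-N-methylacetamide; 20 (trimethylsilyl)methylmagnesium chloride
Product: 21 1-[6-(2,4-dimethoxy-6-methylbenzoyl)-1,2,4,5-tetramethoxynaphthalen-7-yl]-3-(trimethylsilyl)propan-2-one
Conditions: Me3SiCH2MgCl (2 equiv), THF, 0 °C to rt; aq NH4Cl at 0 °C; filter through neutral alumina
Reagents that add atoms: none
Why: Weinreb ketone synthesis, in which the magnesium-chelated tetrahedral adduct stops at single addition and the tetra-ortho-substituted diaryl ketone is too hindered to compete, so the α-silyl ketone should be obtained after a neutral quench.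

Step 11
Reactants: 21 1-[6-(2,4-dimethoxy-6-methylbenzoyl)-1,2,4,5-tetramethoxynaphthalen-7-yl]-3-(trimethylsilyl)propan-2-one
Product: 22 6-(2,4-dimethoxy-6-methylbenzoyl)-1,2,4,5-tetramethoxy-7-[2-(trimethylsilyloxy)prop-2-en-1-yl]naphthalene
Conditions: o-xylene (degassed), 135 °C, base-washed sealed tube; evaporate, use crude
Reagents that add atoms: none
Why: Thermal 1,3-silyl shift from carbon to oxygen in a β-ketosilane (Brook-type rearrangement) is intramolecular and places the enol double bond only at the carbon that carried silicon, so the terminal enol silane should form free of the benzylic isomer.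

Step 12
Reactants: 22 6-(2,4-dimethoxy-6-methylbenzoyl)-1,2,4,5-tetramethoxy-7-[2-(trimethylsilyloxy)prop-2-en-1-yl]naphthalene; 23 malonyl dichloride
Product: 25 6-{[6-(2,4-dimethoxy-6-methylbenzoyl)-1,2,4,5-tetramethoxynaphthalen-7-yl]methyl}-4-hydroxy-2H-pyran-2-one, via dioxohexanoyl chloride 24 (not isolated)
Conditions: 23 (1.05 equiv), Et2O/CH2Cl2, −78 °C to rt; extract into aq NaHCO3, acidify
Reagents that add atoms: none
Why: The terminal carbon of enol silane 22 attacks one acyl chloride of 23 (or the chlorocarbonylketene derived from it), silicon leaves as Me3SiCl and the 3,5-dioxohexanoyl chloride 24 results, which sets pyranone C4–C5. Enolisation of the 1,3-diketone toward the former ketone carbon brings its oxygen within reach of the remaining acyl chloride, a 6-exo-trig O-acylation closes O1–C2, and tautomerisation gives the 4-hydroxy-2-pyranone. The closest known reaction type is the annulation of silyl enol ethers and ketones with malonyl dichloride to 6-substituted 4-hydroxy-2-pyranones. No stereocentre is formed. The step needs regioselectivity between the methyl and the benzylic α-carbon, which the regiodefined terminal enol silane from step 11 secures; because the reagent is symmetrical, O-acylation first and C-acylation second would give the same ring. The diaryl ketone cannot enolise, the methoxyarenes should not be acylated without a Lewis acid, and a near-stoichiometric charge of 23 at low temperature keeps the acidic product from reacting a second time.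

Step 13
Reactants: 25 6-{[6-(2,4-dimethoxy-6-methylbenzoyl)-1,2,4,5-tetramethoxynaphthalen-7-yl]methyl}-4-hydroxy-2H-pyran-2-one
Product: 26 6-(2,4-dimethoxy-6-methylbenzoyl)-7-[(4-hydroxy-2-oxo-2H-pyran-6-yl)methyl]-2,5-dimethoxynaphthalene-1,4-dione
Conditions: (NH4)2Ce(NO3)6 (2.2 equiv), MeCN/H2O 2:1, 0 °C, short reaction time
Reagents that add atoms: water, O
Why: Oxidative demethylation of a 1,4-dimethoxyarene by tetravalent cerium should take place on ring A, the most easily oxidised arene, giving the 2-methoxy-1,4-quinone with both carbonyl oxygens from water; any 4-methoxy-1,2-quinone isomer converges on the same hydroxyquinone in step 14.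

Step 14
Reactants: 26 6-(2,4-dimethoxy-6-methylbenzoyl)-7-[(4-hydroxy-2-oxo-2H-pyran-6-yl)methyl]-2,5-dimethoxynaphthalene-1,4-dione
Product: 27 6-(2,4-dihydroxy-6-methylbenzoyl)-2,5-dihydroxy-7-[(4-hydroxy-2-oxo-2H-pyran-6-yl)methyl]naphthalene-1,4-dione
Conditions: BBr3 (excess), CH2Cl2, −78 °C to rt; H2O, 0 °C
Reagents that add atoms: none
Why: Lewis acid ether cleavage with BBr3 should remove the vinylogous ester methyl at C2, the carbonyl-chelated methyl ethers at C5 and C2′ and the C4′ methyl ether, and hydrolysis of the borates gives the target; the pyranone lactone and the quinone are expected to tolerate the reagent.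

**Compound list**

1 | 2,4,5-trimethoxybenzoic acid | COc1cc(OC)c(C(=O)O)cc1OC | starting material
2 | lithium 2-lithio-3,4,6-trimethoxybenzoate (formed in situ) | [Li]c1c(C(=O)[O-])c(OC)cc(OC)c1OC.[Li+] | intermediate
3 | 3,4,6-trimethoxy-2-methylbenzoic acid | Cc1c(C(=O)O)c(OC)cc(OC)c1OC | intermediate
4 | lithium 2-(lithiomethyl)-3,4,6-trimethoxybenzoate (formed in situ) | [Li]Cc1c(C(=O)[O-])c(OC)cc(OC)c1OC.[Li+] | intermediate
5 | 2-(carboxymethyl)-3,4,6-trimethoxybenzoic acid | OC(=O)Cc1c(C(=O)O)c(OC)cc(OC)c1OC | intermediate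
6 | 5,6,8-trimethoxyisochromane-1,3-dione | COc1cc(OC)c2c(c1OC)CC(=O)OC2=O | intermediate
7 | tert-butyl(but-3-yn-1-yloxy)dimethylsilane | C#CCCO[Si](C)(C)C(C)(C)C | starting material
8 | 2,4-dimethoxy-6-methylbenzaldehyde | Cc1cc(OC)cc(OC)c1C=O | starting material
9 | [4-(tert-butyldimethylsilyloxy)but-1-yn-1-yl]lithium (formed in situ) | [Li]C#CCCO[Si](C)(C)C(C)(C)C | intermediate
10 | rac-5-(tert-butyldimethylsilyloxy)-1-(2,4-dimethoxy-6-methylphenyl)pent-2-yn-1-ol (racemate) | Cc1cc(OC)cc(OC)c1C(O)C#CCCO[Si](C)(C)C(C)(C)C | intermediate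
11 | 5-(tert-butyldimethylsilyloxy)-1-(2,4-dimethoxy-6-methylphenyl)pent-2-yn-1-one | Cc1cc(OC)cc(OC)c1C(=O)C#CCCO[Si](C)(C)C(C)(C)C | intermediate
12 | sodium 5,6,8-trimethoxy-1-oxo-1H-isochromen-3-olate (formed in situ) | [Na+].[O-]C1=Cc2c(OC)c(OC)cc(OC)c2C(=O)O1 | intermediate
13 | sodium 7-[2-(tert-butyldimethylsilyloxy)ethyl]-6-(2,4-dimethoxy-6-methylbenzoyl)-1,2,4-trimethoxynaphthalen-5-olate (formed in situ) | COc1cc(OC)c2c([O-])c(C(=O)c3c(C)cc(OC)cc3OC)c(CCO[Si](C)(C)C(C)(C)C)cc2c1OC.[Na+] | intermediate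
14 | 7-[2-(tert-butyldimethylsilyloxy)ethyl]-6-(2,4-dimethoxy-6-methylbenzoyl)-1,2,4,5-tetramethoxynaphthalene | COc1cc(OC)c2c(OC)c(C(=O)c3c(C)cc(OC)cc3OC)c(CCO[Si](C)(C)C(C)(C)C)cc2c1OC | intermediate
15 | 2-[6-(2,4-dimethoxy-6-methylbenzoyl)-1,2,4,5-tetramethoxynaphthalen-7-yl]ethanol | COc1cc(OC)c2c(OC)c(C(=O)c3c(C)cc(OC)cc3OC)c(CCO)cc2c1OC | intermediate
16 | 2-[6-(2,4-dimethoxy-6-methylbenzoyl)-1,2,4,5-tetramethoxynaphthalen-7-yl]acetaldehyde (not isolated) | COc1cc(OC)c2c(OC)c(C(=O)c3c(C)cc(OC)cc3OC)c(CC=O)cc2c1OC | intermediate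
17 | 2-[6-(2,4-dimethoxy-6-methylbenzoyl)-1,2,4,5-tetramethoxynaphthalen-7-yl]acetic acid | COc1cc(OC)c2c(OC)c(C(=O)c3c(C)cc(OC)cc3OC)c(CC(=O)O)cc2c1OC | intermediate
18 | 1-{2-[6-(2,4-dimethoxy-6-methylbenzoyl)-1,2,4,5-tetramethoxynaphthalen-7-yl]acetyl}imidazole (not isolated) | COc1cc(OC)c2c(OC)c(C(=O)c3c(C)cc(OC)cc3OC)c(CC(=O)n3ccnc3)cc2c1OC | intermediate
19 | 2-[6-(2,4-dimethoxy-6-methylbenzoyl)-1,2,4,5-tetramethoxynaphthalen-7-yl]-N-methoxy-N-methylacetamide | COc1cc(OC)c2c(OC)c(C(=O)c3c(C)cc(OC)cc3OC)c(CC(=O)N(C)OC)cc2c1OC | intermediate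
20 | (trimethylsilyl)methylmagnesium chloride | C[Si](C)(C)C[Mg]Cl | starting material
21 | 1-[6-(2,4-dimethoxy-6-methylbenzoyl)-1,2,4,5-tetramethoxynaphthalen-7-yl]-3-(trimethylsilyl)propan-2-one | COc1cc(OC)c2c(OC)c(C(=O)c3c(C)cc(OC)cc3OC)c(CC(=O)C[Si](C)(C)C)cc2c1OC | intermediate
22 | 6-(2,4-dimethoxy-6-methylbenzoyl)-1,2,4,5-tetramethoxy-7-[2-(trimethylsilyloxy)prop-2-en-1-yl]naphthalene | COc1cc(OC)c2c(OC)c(C(=O)c3c(C)cc(OC)cc3OC)c(CC(=C)O[Si](C)(C)C)cc2c1OC | intermediate
23 | malonyl dichloride | O=C(Cl)CC(=O)Cl | starting material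
24 | 6-[6-(2,4-dimethoxy-6-methylbenzoyl)-1,2,4,5-tetramethoxynaphthalen-7-yl]-3,5-dioxohexanoyl chloride (not isolated) | COc1cc(OC)c2c(OC)c(C(=O)c3c(C)cc(OC)cc3OC)c(CC(=O)CC(=O)CC(=O)Cl)cc2c1OC | intermediate
25 | 6-{[6-(2,4-dimethoxy-6-methylbenzoyl)-1,2,4,5-tetramethoxynaphthalen-7-yl]methyl}-4-hydroxy-2H-pyran-2-one | COc1cc(OC)c2c(OC)c(C(=O)c3c(C)cc(OC)cc3OC)c(Cc3cc(O)cc(=O)o3)cc2c1OC | intermediate
26 | 6-(2,4-dimethoxy-6-methylbenzoyl)-7-[(4-hydroxy-2-oxo-2H-pyran-6-yl)methyl]-2,5-dimethoxynaphthalene-1,4-dione | COC1=CC(=O)c2c(OC)c(C(=O)c3c(C)cc(OC)cc3OC)c(Cc3cc(O)cc(=O)o3)cc2C1=O | intermediate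
27 | 6-(2,4-dihydroxy-6-methylbenzoyl)-2,5-dihydroxy-7-[(4-hydroxy-2-oxo-2H-pyran-6-yl)methyl]naphthalene-1,4-dione (CNP0158797.0) | Cc1cc(O)cc(O)c1C(=O)c1c(Cc2cc(O)cc(=O)o2)cc2c(c1O)C(=O)C=C(O)C2=O | target

**Count**

Total steps: 14. Longest linear sequence: 12 (steps 1–3 and 6–14); steps 4–5 prepare the ynone in a side branch.

**Steps most likely to fail**

Step 12. The HCl released during acylation may cleave the enol silane before the carbon–carbon bond forms, or the acidic pyranone may be acylated a second time, so that conversion stalls or gives mixtures. The fallback closes the ring the conventional way, at oxygen, and sets out from acid 17. Activation as acyl imidazolide 18 and reaction with the lithium dienolate of 2,2,6-trimethyl-4H-1,3-dioxin-4-one (LiN(SiMe3)2, at least 2 equiv, THF, −78 °C) should give 6-{3-[6-(2,4-dimethoxy-6-methylbenzoyl)-1,2,4,5-tetramethoxynaphthalen-7-yl]-2-oxopropyl}-2,2-dimethyl-4H-1,3-dioxin-4-one F1. Heating in toluene at 110 °C expels acetone, and the acylketene is trapped by the enol oxygen of the side-chain ketone. The fallback comes back to the route at pyranone 25.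

Step 13. Tetravalent cerium may also oxidise the enolic hydroxypyranone at its C3, or over-oxidise the other methoxyarene rings, so chemoselectivity for ring A may be lost. The fallback inverts the order of the last two operations and sets out from 25. BBr3 (CH2Cl2, −78 °C to rt, work-up under argon) cleaves all six methyl ethers to 6-{[6-(2,4-dihydroxy-6-methylbenzoyl)-1,2,4,5-tetrahydroxynaphthalen-7-yl]methyl}-4-hydroxy-2H-pyran-2-one F2. Its 1,2,4-trihydroxynaphthalene unit is then oxidised by air (O2, EtOAc/pH 7 phosphate buffer, rt) to the 2-hydroxy-1,4-quinone. The fallback comes back to the route at target 27.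

Step 1. Lithiation may take place at C3 between the two methoxy groups, or s-BuLi may displace the methoxy group ortho to the carboxylate, so regiocontrol at C6 may be lost. The fallback uses a stronger directing group and sets out from 1. The acid is converted into N,N-diethyl-2,4,5-trimethoxybenzamide F3 ((COCl)2, cat. DMF, CH2Cl2; then Et2NH). Amide-directed ortho-lithiation (s-BuLi/TMEDA, THF, −78 °C) and MeI should give N,N-diethyl-3,4,6-trimethoxy-2-methylbenzamide F4. Cp2Zr(H)Cl, generated from Cp2ZrCl2 and LiAlH(O-t-Bu)3 in THF, reduces the hindered tertiary amide to 3,4,6-trimethoxy-2-methylbenzaldehyde F5. Pinnick oxidation (NaClO2, NaH2PO4, 2-methyl-2-butene) then brings the fallback back to the route at acid 3.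

**Further compounds**

F1 | step 12 | 6-{3-[6-(2,4-dimethoxy-6-methylbenzoyl)-1,2,4,5-tetramethoxynaphthalen-7-yl]-2-oxopropyl}-2,2-dimethyl-4H-1,3-dioxin-4-one | COc1cc(OC)c2c(OC)c(C(=O)c3c(C)cc(OC)cc3OC)c(CC(=O)CC3=CC(=O)OC(C)(C)O3)cc2c1OC
F2 | step 13 | 6-{[6-(2,4-dihydroxy-6-methylbenzoyl)-1,2,4,5-tetrahydroxynaphthalen-7-yl]methyl}-4-hydroxy-2H-pyran-2-one | Cc1cc(O)cc(O)c1C(=O)c1c(Cc2cc(O)cc(=O)o2)cc2c(O)c(O)cc(O)c2c1O
F3 | step 1 | N,N-diethyl-2,4,5-trimethoxybenzamide | CCN(CC)C(=O)c1cc(OC)c(OC)cc1OC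
F4 | step 1 | N,N-diethyl-3,4,6-trimethoxy-2-methylbenzamide | CCN(CC)C(=O)c1c(C)c(OC)c(OC)cc1OC
F5 | step 1 | 3,4,6-trimethoxy-2-methylbenzaldehyde | Cc1c(C=O)c(OC)cc(OC)c1OC
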